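The runs are simulated from invented constants; scatter was added.

47.1 % of the starting material consumed in the delta run stands as target at its last reading, and I carry this forward as the target share: target divided by starting material consumed, which the trade calls a selectivity.

in all of them: starting material 0.050 M
- delta: reagent 0.15 M; temperature 0 °C; run made earlier
- north-west: reagent 0.0750 M; temperature 0 °C; time 80 min
- south-east: reagent 0.0750 M; at −20 °C until 40 min, from then on at 20 °C; time 80 min
- east: reagent 0.0750 M; temperature −20 °C; time 80 min
- north: reagent 0.0750 M; temperature 20 °C; time 80 min

delta run (percent of the starting material charged)

| time / min | target / % | starting material / % |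
|---|---|---|
| 3.00 | 11.4 | 76.1 |
| 6.00 | 20.5 | 57.4 |
| 10.0 | 27.7 | 41.8 |
| 15.0 | 33.8 | 28.6 |
| 20.0 | 38.5 | 19.9 |
| 25.0 | 40.5 | 14.1 |

(readings scatter by 0.5 percentage points)

1. the flask that comes out highest in amount of target, in percent of the starting material charged, or "all alike" when all lie within 1.5 percentage points (north-west / south-east / east / north / all alike)
2. target at the end, in percent of the starting material charged, north-west
3. target at the end, in percent of the starting material charged, south-east
4. target at the end, in percent of the starting material charged, east
5. target at the end, in percent of the starting material charged, north

- in percentages every species weighs as the starting material in it: one homo dimer counts as two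
- what was read earlier has a scatter of 0.5 percentage points, one standard deviation
- candidate steps: starting material + reagent <-> target; starting material + reagent -> isomer of the product A; starting material + reagent -> second isomer; 2 starting material -> homo dimer; target <-> isomer of the product B
- the earlier runs do not show what temperature does; that part of a forecast is a guess

Starting material is charged at 0.050 M against 0.0750 M of reagent, so it is the limiting reagent in the new flasks, and the question becomes a balance on it. The share reads 47.7 % at 3.00 min and 47.1 % at 25.0 min, so the split does not visibly drift during the delta run. If the split carries over to a new flask, its target is the share times the starting material it consumes.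

To find the consumption, I take the loss as a constant times starting material times reagent, with one reagent lost per starting material. The last delta reading then gives 0.0108 /M/s. North-west is at the same temperature as the delta run, and the same law leaves 11.1 % of its starting material after 80 min. My reckoning for north-west is therefore 41.9 % target.

I expect that figure to run high. North-west has half the reagent of the delta run, and the candidate step to homo dimer takes two starting material and no reagent, so the share in north-west can lie lower. I put no number on that. For the other flasks, temperature remains a guess.

The forecast gives 41.5 % for north-west, 45 % for south-east, 21 % for east and 44 % for north, and it names south-east as highest: “South-east edges north, but this is uncertain.”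

North-west comes out highest at 36.2 %, with south-east at 33.1 %, north at 29.6 % and east at 20.4 %.

    starting material + reagent ⇌ target (K = 520 /M, k = 0.0250 /M/s, Ea = 52.0 kJ/mol, ΔH = 2.00 kJ/mol)
    starting material + reagent → isomer of the product A (k = 0.0180 /M/s, Ea = 61.0 kJ/mol)
    starting material + reagent → second isomer (k = 0.00910 /M/s, Ea = 57.0 kJ/mol)
    2 starting material → homo dimer (k = 0.0120 /M/s, Ea = 58.0 kJ/mol)
    target ⇌ isomer of the product B (K = 0.230, k = 4.10 × 10⁻⁴ /s, Ea = 83.0 kJ/mol, ΔH = −26.0 kJ/mol)
    (constants at 20 °C)

North-west consumes 91.0 % of its starting material, so its target share is 39.8 %, less than the 47.1 % of the delta run, and its homo dimer stands at 14.8 %. A neighbour of south-east, charged with less reagent at 0.030 M, consumes 87.2 % of its starting material. The delta share would make that 41.1 % target, but this neighbour gives 19.7 % target, with homo dimer at 37.1 %.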